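**Plan**

- Retrosynthesis: after the four methoxymethyl ethers are removed, each prenyl chain is cut between the benzylic CH2 on C6 or C8 of ring A and the CH= carbon of its 2-methylprop-1-enyl unit. The two chloromethyl carbons left behind are traced back through CH2OH and CHO to the free C6–H and C8–H of kaempferol.
- Enabling feature: C6 lies between O5 and O7, and C8 between O7 and the ring oxygen O1, so these two ring A carbons take up a one-carbon electrophile. Each benzylic carbon made this way has no beta hydrogen and can be joined to a preformed isobutenyl carbon.
- Forward order: no ring is built, because rings A, B and C come with kaempferol. One carbon is placed on C6 and on C8, the four hydroxyls are masked, the aldehydes are reduced and chlorinated, both four-carbon units are attached in one double cross-coupling, and the ethers are removed.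
- Stereochemistry: the target has no stereocentre and both alkenes end in a CMe2 group. Only the position of each double bond matters, and the alkenyl boronate fixes it.

Key step: step 5

Assumption: in trifluoroacetic acid the phloroglucinol-type ring A of kaempferol is taken to be far more nucleophilic than the 4-hydroxyphenyl ring B, which is deactivated by conjugation with the protonated pyranone, so formylation is expected to stop at C6 and C8.

**Route**

Step 1
Reactants: 1 kaempferol; 2 hexamethylenetetramine
Product: 3 3,5,7-trihydroxy-2-(4-hydroxyphenyl)-4-oxo-4H-chromene-6,8-dicarbaldehyde (6,8-diformylkaempferol)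
Conditions: hexamethylenetetramine (6 equiv), CF3CO2H, 90 °C; then 3 M aq. HCl, 60 °C
Reagents that add atoms: hexamethylenetetramine (2), C1N2CN3CN1CN(C2)C3; water, O
Why: Duff formylation, in which iminium ions from protonated hexamethylenetetramine attack C6 and C8 of ring A (each ortho and para to oxygen), the benzylamine adducts are dehydrogenated in the medium by hydride transfer, and the acid work-up hydrolyses the iminium groups to aldehydes, while ring B and the fully substituted C2 and C3 should stay untouched.

Step 2
Reactants: 3 6,8-diformylkaempferol
Product: 4 3,5,7-tris(methoxymethoxy)-2-[4-(methoxymethoxy)phenyl]-4-oxo-4H-chromene-6,8-dicarbaldehyde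
Conditions: NaH (6 equiv), MOMCl (6 equiv), DMF, 0 °C to rt
Reagents that add atoms: chloromethyl methyl ether, COCCl
Why: Williamson-type O-alkylation (methoxymethyl ether formation) of the four sodium aryloxide and enolate oxygens by the very reactive chloromethyl ether, with excess NaH so that the chelated 5-OH between the C4 carbonyl and the 6-formyl group is also alkylated; the aldehydes carry no enolisable hydrogen and should survive.

Step 3
Reactants: 4 tetrakis(methoxymethyl) dialdehyde
Product: 5 6,8-bis(hydroxymethyl)-3,5,7-tris(methoxymethoxy)-2-[4-(methoxymethoxy)phenyl]chromen-4-one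
Conditions: NaBH4 (1.5 equiv), THF/MeOH, 0 °C; aq. NH4Cl work-up
Reagents that add atoms: none
Why: Borohydride reduction, chemoselective because aryl aldehydes are reduced much faster than the vinylogous-ester C4 carbonyl of a 3-alkoxyflavone, so at 0 °C only the two formyl groups should react and the acetals are inert to hydride.

Step 4
Reactants: 5 bis(hydroxymethyl) compound
Product: 6 6,8-bis(chloromethyl)-3,5,7-tris(methoxymethoxy)-2-[4-(methoxymethoxy)phenyl]chromen-4-one
Conditions: PPh3 (2.6 equiv), N-chlorosuccinimide (2.6 equiv), THF, 0 °C to rt; short silica plug, used at once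
Reagents that add atoms: N-chlorosuccinimide, O=C1CCC(=O)N1Cl
Why: Appel-type chlorination, in which the chlorophosphonium salt from PPh3 and N-chlorosuccinimide activates both primary benzylic hydroxyls and chloride displaces triphenylphosphine oxide under essentially neutral conditions that the four acetals and the chromenone tolerate.

Step 5
Reactants: 6 bis(chloromethyl) compound; 7 2-methylprop-1-enylboronic acid pinacol ester [4,4,5,5-tetramethyl-2-(2-methylprop-1-enyl)-1,3,2-dioxaborolane]
Product: 8 3,5,7-tris(methoxymethoxy)-2-[4-(methoxymethoxy)phenyl]-6,8-bis(3-methylbut-2-enyl)chromen-4-one (6,8-diprenylkaempferol tetrakis(methoxymethyl) ether)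
Conditions: 7 (3 equiv), Pd(PPh3)4 (zerovalent palladium, 10 mol %), powdered K3PO4 (6 equiv), degassed 1,4-dioxane with a little water (about 20:1), 85 °C
Reagents that add atoms: 2-methylprop-1-enylboronic acid pinacol ester (7), CC(C)=CB1OC(C)(C)C(C)(C)O1
Why: Zerovalent palladium adds oxidatively to each benzylic C–Cl bond of 6 to give a benzylpalladium chloride (divalent palladium) that has no beta hydrogen and therefore cannot undergo beta-hydride elimination. The boronate 7, activated by phosphate and hydroxide, transfers its 2-methylprop-1-enyl group to palladium with the alkene intact, and reductive elimination forms the CH2–CH bond and regenerates zerovalent palladium, the cycle running twice per molecule. The closest known reaction type is the Suzuki–Miyaura coupling of benzyl halides with alkenylboron reagents. No ring is closed and no stereocentre is formed. The selectivity required is positional: the new bond must end at the CH terminus of the trisubstituted alkene, which is secured because boron sits on that sp2 carbon and no allylpalladium species that could transpose to a 1,1-dimethylallyl isomer is involved. Both electrophilic sites are of the same kind (each flanked by two ether oxygens), excess 7 should drive both couplings, and the methoxymethyl ethers, the C4 carbonyl and the product alkenes are inert to the mildly basic medium.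

Step 6
Reactants: 8 6,8-diprenylkaempferol tetrakis(methoxymethyl) ether
Product: 9 6,8-diprenylkaempferol [3,5,7-trihydroxy-2-(4-hydroxyphenyl)-6,8-bis(3-methylbut-2-enyl)chromen-4-one]
Conditions: 3 M aq. HCl, MeOH, 45 °C
Reagents that add atoms: none
Why: Acid-catalysed acetal exchange with methanol (methoxymethyl ether cleavage) frees the four hydroxyls, and dilute acid at this temperature is the usual way to unmask ortho-prenylphenols without cyclising them to dimethylchromans.

**Compound list**

1 | kaempferol | O=c1c(O)c(-c2ccc(O)cc2)oc2cc(O)cc(O)c12 | starting material
2 | hexamethylenetetramine | C1N2CN3CN1CN(C2)C3 | starting material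
3 | 3,5,7-trihydroxy-2-(4-hydroxyphenyl)-4-oxo-4H-chromene-6,8-dicarbaldehyde | O=Cc1c(O)c(C=O)c2oc(-c3ccc(O)cc3)c(O)c(=O)c2c1O | intermediate
4 | 3,5,7-tris(methoxymethoxy)-2-[4-(methoxymethoxy)phenyl]-4-oxo-4H-chromene-6,8-dicarbaldehyde | O=Cc1c(OCOC)c(C=O)c2oc(-c3ccc(OCOC)cc3)c(OCOC)c(=O)c2c1OCOC | intermediate
5 | 6,8-bis(hydroxymethyl)-3,5,7-tris(methoxymethoxy)-2-[4-(methoxymethoxy)phenyl]chromen-4-one | OCc1c(OCOC)c(CO)c2oc(-c3ccc(OCOC)cc3)c(OCOC)c(=O)c2c1OCOC | intermediate
6 | 6,8-bis(chloromethyl)-3,5,7-tris(methoxymethoxy)-2-[4-(methoxymethoxy)phenyl]chromen-4-one | ClCc1c(OCOC)c(CCl)c2oc(-c3ccc(OCOC)cc3)c(OCOC)c(=O)c2c1OCOC | intermediate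
7 | 2-methylprop-1-enylboronic acid pinacol ester | CC(C)=CB1OC(C)(C)C(C)(C)O1 | starting material
8 | 3,5,7-tris(methoxymethoxy)-2-[4-(methoxymethoxy)phenyl]-6,8-bis(3-methylbut-2-enyl)chromen-4-one | CC(C)=CCc1c(OCOC)c(CC=C(C)C)c2oc(-c3ccc(OCOC)cc3)c(OCOC)c(=O)c2c1OCOC | intermediate
9 | 6,8-diprenylkaempferol | CC(C)=CCc1c(O)c(CC=C(C)C)c2oc(-c3ccc(O)cc3)c(O)c(=O)c2c1O | target

**Step count**

Total step count: 6. Longest linear sequence: 6 steps (1 to 9).

**Steps most likely to fail**

Step 5 (key coupling). The electron-rich benzylic C–Cl bonds may be hydrolysed by the aqueous phosphate before oxidative addition. Slow transmetalation of the hindered pinacol boronate may also let benzylpalladium species homocouple into oligomers or leave the reaction at the mono-coupled stage. The fallback sets out from 6 and replaces the base-dependent boron transmetalation with a neutral tin transmetalation, a Migita–Stille coupling with tributyl(2-methylprop-1-enyl)stannane, Pd(PPh3)4, anhydrous toluene, 90 °C, with no base and no water. The same CH2–CH bonds would form and the route is rejoined at 8. No compound outside the list arises on this path (entry F0).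

Step 1 (Duff diformylation). The second formylation may stall on the ring already deactivated by the first formyl group, ring B may be formylated in competition, and aminomethylated oligomers may lower mass recovery. The fallback sets out from 1 and installs the two carbons by halogenation and carbonylation. Kaempferol is fully protected with NaH and MOMCl in DMF to give 3,5,7-tris(methoxymethoxy)-2-[4-(methoxymethoxy)phenyl]chromen-4-one F1. Iodination with N-iodosuccinimide in DMF at the two remaining ring A positions would give 6,8-diiodo-3,5,7-tris(methoxymethoxy)-2-[4-(methoxymethoxy)phenyl]chromen-4-one F2. A palladium-catalysed reductive carbonylation (PdCl2[Ph2P(CH2)3PPh2], CO, Et3SiH, Na2CO3, DMF, 90 °C) would then turn both C–I bonds into formyl groups. The route is rejoined at 4.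

Step 4 (chlorination). The benzylic chlorides, each flanked by two ether oxygens, may ionise during formation or handling, leading to loss of a neighbouring methoxymethyl group, self-alkylation or solvolysis on silica. The fallback sets out from 5 and avoids the halide altogether. Methyl chloroformate and pyridine in CH2Cl2 at 0 °C would give the covalent, non-ionising 6,8-bis[(methoxycarbonyloxy)methyl]-3,5,7-tris(methoxymethoxy)-2-[4-(methoxymethoxy)phenyl]chromen-4-one F3. This benzylic carbonate would be coupled directly with 7 under [Pd(C3H5)Cl]2 and 1,5-bis(diphenylphosphino)pentane in DMF at 80 °C, where decarboxylation releases methoxide as the internal base for boron. The route is rejoined at 8.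

**Further compounds**

F0 | step 5 | none | none
F1 | step 1 | 3,5,7-tris(methoxymethoxy)-2-[4-(methoxymethoxy)phenyl]chromen-4-one | COCOc1ccc(-c2oc3cc(OCOC)cc(OCOC)c3c(=O)c2OCOC)cc1
F2 | step 1 | 6,8-diiodo-3,5,7-tris(methoxymethoxy)-2-[4-(methoxymethoxy)phenyl]chromen-4-one | COCOc1ccc(-c2oc3c(I)c(OCOC)c(I)c(OCOC)c3c(=O)c2OCOC)cc1
F3 | step 4 | 6,8-bis[(methoxycarbonyloxy)methyl]-3,5,7-tris(methoxymethoxy)-2-[4-(methoxymethoxy)phenyl]chromen-4-one | COC(=O)OCc1c(OCOC)c(COC(=O)OC)c2oc(-c3ccc(OCOC)cc3)c(OCOC)c(=O)c2c1OCOC
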